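**Retrosynthetic overview**

- The target has three purchased benzene rings and no stereocentre: ring A (C1 OMe, C3 OH, C4 aryl, C5 CH2CH2), ring B (2,5-dihydroxyphenyl on C4) and ring C (3-hydroxyphenyl at the end of the Cα–Cβ bridge).
- The strategy rests on C5 of ring A: the carbon carrying the Cα–Cβ bridge is a former oxygen position of a symmetric 2-aryl-5-methoxyresorcinol, in which ring B sits between two equivalent hydroxyls. One hydroxyl becomes the C3–OH, the other the C5 triflate.
- Key disconnection: the C5–Cα and Cβ–ring C bonds are cut together, giving the ring A triflate, vinylboronic acid pinacol ester and 3-(benzyloxy)phenyllithium. The boron left on Cβ is removed by protodeboronation.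
- The A–B biaryl bond comes from a Negishi coupling of the 5-methoxyresorcinol bis(methoxymethyl) ether, metalated between its two acetal ethers, with dibenzylated bromohydroquinone.
- No ring is formed. The rings are joined A–B first (step 3), then A–C through the two-carbon linchpin (step 7); global debenzylation comes last.

Key step: step 7

Assumption: the A–B biaryl axis (three ortho substituents, all small) is taken as freely rotating at room temperature, so no axial descriptor is carried.

**Route**

Step 1
Reactants: 1 5-methoxyresorcinol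
Product: 2 1-methoxy-3,5-bis(methoxymethoxy)benzene
Conditions: NaH (2.4 equiv), MOMCl (2.4 equiv), DMF, 0 °C → rt
Reagents that add atoms: chloromethyl methyl ether, COCCl
Why: Williamson-type O-alkylation of both phenoxides gives the two methoxymethyl ethers that will direct the metalation in step 3.

Step 2
Reactants: 3 bromohydroquinone
Product: 4 1,4-bis(benzyloxy)-2-bromobenzene
Conditions: BnBr (2.3 equiv), K2CO3 (3 equiv), DMF, rt, N2
Reagents that add atoms: benzyl bromide, BrCc1ccccc1
Why: Williamson ether synthesis on both hydroquinone hydroxyls, run under nitrogen to keep the hydroquinone from oxidising, leaves the aryl bromide untouched for cross-coupling.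

Step 3
Reactants: 2 1-methoxy-3,5-bis(methoxymethoxy)benzene, 4 1,4-bis(benzyloxy)-2-bromobenzene
Product: 7 2-[2,5-bis(benzyloxy)phenyl]-5-methoxy-1,3-bis(methoxymethoxy)benzene, via aryllithium 5 (not isolated), via arylzinc chloride 6 (not isolated)
Conditions: n-BuLi, THF, 0 °C; ZnCl2, 0 °C → rt; then 4, Pd2(dba)3 (1 mol%), RuPhos (2-dicyclohexylphosphino-2',6'-diisopropoxybiphenyl, 4 mol%), THF, 65 °C
Reagents that add atoms: none
Why: Directed ortho-metalation takes the proton flanked by both methoxymethyl ethers (doubly chelated, most acidic site), and after transmetalation to zinc a Negishi cross-coupling with a bulky dialkylbiarylphosphine ligand forms the tri-ortho-substituted biaryl bond.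

Step 4
Reactants: 7 2-[2,5-bis(benzyloxy)phenyl]-5-methoxy-1,3-bis(methoxymethoxy)benzene
Product: 8 2-[2,5-bis(benzyloxy)phenyl]-5-methoxybenzene-1,3-diol
Conditions: 3 M HCl, MeOH/THF, 50 °C
Reagents that add atoms: none
Why: Acid-catalysed acetal methanolysis removes both methoxymethyl groups while benzyl and methyl ethers are inert, and the excess methanol traps the methoxymethyl cation as dimethoxymethane so that the electron-rich ring A is not alkylated.

Step 5
Reactants: 8 2-[2,5-bis(benzyloxy)phenyl]-5-methoxybenzene-1,3-diol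
Product: 9 3-(benzyloxy)-2-[2,5-bis(benzyloxy)phenyl]-5-methoxyphenol
Conditions: BnBr (1.0 equiv), K2CO3 (1.1 equiv), acetone, 50 °C; unreacted 8 recovered and recycled
Reagents that add atoms: benzyl bromide, BrCc1ccccc1
Why: Williamson mono-O-alkylation of a diol whose two hydroxyls are equivalent by symmetry should give a single mono-ether whichever oxygen reacts, and limiting the bromide together with the large polarity gaps between diol, mono-ether and bis-ether makes the mono-ether separable.

Step 6
Reactants: 9 3-(benzyloxy)-2-[2,5-bis(benzyloxy)phenyl]-5-methoxyphenol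
Product: 10 3-(benzyloxy)-2-[2,5-bis(benzyloxy)phenyl]-5-methoxyphenyl trifluoromethanesulfonate
Conditions: Tf2O, pyridine, CH2Cl2, 0 °C
Reagents that add atoms: trifluoromethanesulfonic anhydride, O=S(=O)(OS(=O)(=O)C(F)(F)F)C(F)(F)F
Why: O-Sulfonylation (triflation) of the one remaining phenol turns the former oxygen position C5 into the electrophilic site for palladium.

Step 7
Reactants: 10 3-(benzyloxy)-2-[2,5-bis(benzyloxy)phenyl]-5-methoxyphenyl trifluoromethanesulfonate, 11 1-(benzyloxy)-3-bromobenzene, 12 vinylboronic acid pinacol ester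
Product: 15 2-{1-[3-(benzyloxy)phenyl]-2-[3-(benzyloxy)-2-(2,5-bis(benzyloxy)phenyl)-5-methoxyphenyl]ethyl}-4,4,5,5-tetramethyl-1,3,2-dioxaborolane (racemic), via aryllithium 13 (not isolated), via vinylboron ate complex 14 (not isolated)
Conditions: 11, n-BuLi, THF, −78 °C; 12, −78 °C → rt; volatiles removed in vacuo; then 10 (0.75 equiv), Pd(OAc)2 (3 mol%), 1,1′-bis(dicyclohexylphosphino)ferrocene (3.6 mol%), THF, 60 °C
Reagents that add atoms: none
Why: Aryllithium 13 adds to boron of 12 to give the four-coordinate vinylboronate 14; zerovalent palladium, formed from Pd(OAc)2 and the diphosphine, inserts into the C5–OTf bond of 10, and the resulting cationic divalent arylpalladium binds the vinyl group of 14. This π-activation triggers a 1,2-shift of the ring C aryl from boron to the boron-bearing carbon (Cβ) while the terminal carbon (Cα) bonds to palladium, and reductive elimination then forms the C5–Cα bond and returns zerovalent palladium. The reaction is a direct application of the known palladium-catalysed conjunctive cross-coupling of vinylboron ate complexes with aryl triflates. No ring is closed, and the one new stereocentre at Cβ is not controlled (achiral ligand, racemate) and is erased in step 8. The selectivity needed is conjunctive coupling over direct Suzuki-type transfer of aryl or vinyl and over β-hydride elimination: the non-coordinating triflate keeps palladium cationic, bromine–lithium exchange with n-BuLi leaves no lithium halide (only 1-bromobutane, removed with the solvent), and the wide-bite-angle ferrocenyl diphosphine speeds reductive elimination. Both ring A ethers are meta to the C–OTf carbon and so do not retard oxidative addition by resonance, and the position of the bridge on ring A was fixed beforehand by the symmetry of diol 8.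

Step 8
Reactants: 15 2-{1-[3-(benzyloxy)phenyl]-2-[3-(benzyloxy)-2-(2,5-bis(benzyloxy)phenyl)-5-methoxyphenyl]ethyl}-4,4,5,5-tetramethyl-1,3,2-dioxaborolane (racemic)
Product: 16 1-(benzyloxy)-2-[2,5-bis(benzyloxy)phenyl]-3-{2-[3-(benzyloxy)phenyl]ethyl}-5-methoxybenzene
Conditions: Bu4NF·3H2O (3 equiv), toluene, 90 °C, N2
Reagents that add atoms: none
Why: Fluoride-promoted protodeboronation of a benzylic boronic ester, in which fluoride forms the boron ate complex and the benzylic C–B bond is cleaved with protonation by the water of hydration, removes the only stereocentre and leaves all ethers intact.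

Step 9
Reactants: 16 1-(benzyloxy)-2-[2,5-bis(benzyloxy)phenyl]-3-{2-[3-(benzyloxy)phenyl]ethyl}-5-methoxybenzene
Product: 17 2-{2-hydroxy-6-[2-(3-hydroxyphenyl)ethyl]-4-methoxyphenyl}benzene-1,4-diol (CNP0121738.0)
Conditions: H2 (1 atm), 10% Pd/C, EtOAc/MeOH, rt; work-up under N2
Reagents that add atoms: none
Why: Catalytic hydrogenolysis cleaves the four benzyl ethers while the aryl methyl ether and the saturated bridge are inert, and an inert work-up protects the hydroquinone ring B from air oxidation.

**Compound list**

1 | 5-methoxyresorcinol | COc1cc(O)cc(O)c1 | starting material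
2 | 1-methoxy-3,5-bis(methoxymethoxy)benzene | COc1cc(OCOC)cc(OCOC)c1 | intermediate
3 | bromohydroquinone | Oc1ccc(O)c(Br)c1 | starting material
4 | 1,4-bis(benzyloxy)-2-bromobenzene | Brc1cc(OCc2ccccc2)ccc1OCc1ccccc1 | intermediate
5 | [4-methoxy-2,6-bis(methoxymethoxy)phenyl]lithium | COc1cc(OCOC)c([Li])c(OCOC)c1 | intermediate
6 | [4-methoxy-2,6-bis(methoxymethoxy)phenyl]zinc chloride | COc1cc(OCOC)c([Zn]Cl)c(OCOC)c1 | intermediate
7 | 2-[2,5-bis(benzyloxy)phenyl]-5-methoxy-1,3-bis(methoxymethoxy)benzene | COc1cc(OCOC)c(-c2cc(OCc3ccccc3)ccc2OCc2ccccc2)c(OCOC)c1 | intermediate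
8 | 2-[2,5-bis(benzyloxy)phenyl]-5-methoxybenzene-1,3-diol | COc1cc(O)c(-c2cc(OCc3ccccc3)ccc2OCc2ccccc2)c(O)c1 | intermediate
9 | 3-(benzyloxy)-2-[2,5-bis(benzyloxy)phenyl]-5-methoxyphenol | COc1cc(O)c(-c2cc(OCc3ccccc3)ccc2OCc2ccccc2)c(OCc2ccccc2)c1 | intermediate
10 | 3-(benzyloxy)-2-[2,5-bis(benzyloxy)phenyl]-5-methoxyphenyl trifluoromethanesulfonate | COc1cc(OCc2ccccc2)c(-c2cc(OCc3ccccc3)ccc2OCc2ccccc2)c(OS(=O)(=O)C(F)(F)F)c1 | intermediate
11 | 1-(benzyloxy)-3-bromobenzene | Brc1cccc(OCc2ccccc2)c1 | starting material
12 | vinylboronic acid pinacol ester (4,4,5,5-tetramethyl-2-vinyl-1,3,2-dioxaborolane) | C=CB1OC(C)(C)C(C)(C)O1 | starting material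
13 | 3-(benzyloxy)phenyllithium | [Li]c1cccc(OCc2ccccc2)c1 | intermediate
14 | lithium [3-(benzyloxy)phenyl](pinacolato)vinylborate | [Li+].C=C[B-]1(c2cccc(OCc3ccccc3)c2)OC(C)(C)C(C)(C)O1 | intermediate
15 | 2-{1-[3-(benzyloxy)phenyl]-2-[3-(benzyloxy)-2-(2,5-bis(benzyloxy)phenyl)-5-methoxyphenyl]ethyl}-4,4,5,5-tetramethyl-1,3,2-dioxaborolane, racemic at the boron-bearing carbon | COc1cc(OCc2ccccc2)c(-c2cc(OCc3ccccc3)ccc2OCc2ccccc2)c(CC(B2OC(C)(C)C(C)(C)O2)c2cccc(OCc3ccccc3)c2)c1 | intermediate
16 | 1-(benzyloxy)-2-[2,5-bis(benzyloxy)phenyl]-3-{2-[3-(benzyloxy)phenyl]ethyl}-5-methoxybenzene | COc1cc(OCc2ccccc2)c(-c2cc(OCc3ccccc3)ccc2OCc2ccccc2)c(CCc2cccc(OCc3ccccc3)c2)c1 | intermediate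
17 | 2-{2-hydroxy-6-[2-(3-hydroxyphenyl)ethyl]-4-methoxyphenyl}benzene-1,4-diol (CNP0121738.0) | COc1cc(O)c(-c2cc(O)ccc2O)c(CCc2cccc(O)c2)c1 | target

**Step count**

Total: 9 steps. Longest linear sequence: 8 steps (steps 1, 3, 4, 5, 6, 7, 8, 9, from 5-methoxyresorcinol).

**Steps most likely to fail**

1. Step 7. Oxidative addition at the C–OTf bond next to the bulky ring B may be slow, so that direct Suzuki-type transfer of aryl or vinyl from the ate complex, β-hydride elimination from the alkylpalladium, or inhibition by traces of bromide take over. KOTf as a halide scavenger or a diamino-bis(diarylphosphino)ferrocene ligand would be tried first. The fallback sets out from 10, 11 and 12 and comes back at 16, so that step 8 is not needed. Bromide 11 and boronate 12 are joined by an ordinary Suzuki–Miyaura coupling (PdCl2(dppf), K2CO3, dioxane/H2O, 80 °C; dppf = 1,1′-bis(diphenylphosphino)ferrocene) to 1-(benzyloxy)-3-vinylbenzene F1. Anti-Markovnikov hydroboration with 9-borabicyclo[3.3.1]nonane (THF, rt) gives 9-{2-[3-(benzyloxy)phenyl]ethyl}-9-borabicyclo[3.3.1]nonane F2. B-alkyl Suzuki–Miyaura coupling of F2 with triflate 10 (PdCl2(dppf), K3PO4, THF/H2O, 65 °C) then delivers 16 with the whole saturated bridge in place.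

2. Step 8. Cleavage of the C–B bond of a secondary benzylic boronate may be sluggish, and air oxidation to the alcohol may compete on prolonged heating. The fallback sets out from 15 and comes back at 17. Oxidation with NaBO3·4H2O (THF/H2O, rt) gives the racemic alcohol 1-[3-(benzyloxy)phenyl]-2-{3-(benzyloxy)-2-[2,5-bis(benzyloxy)phenyl]-5-methoxyphenyl}ethanol F3. Methanesulfonyl chloride and Et3N (CH2Cl2, 0 °C) give the benzylic mesylate F4, which is not isolated. DBU (toluene, 80 °C) eliminates it under basic conditions to the (E)-stilbene 1-(benzyloxy)-2-[2,5-bis(benzyloxy)phenyl]-3-{(E)-2-[3-(benzyloxy)phenyl]ethenyl}-5-methoxybenzene F5; the basic medium avoids a benzylic cation that could cyclise onto ring B. Hydrogenation over 10% Pd/C (H2, EtOAc/MeOH) saturates the alkene and removes the four benzyl groups in one operation to give 17.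

3. Step 5. Over-alkylation to the bis-ether and incomplete conversion give a near-statistical distribution that limits throughput. The fallback sets out from 8 and comes back at 10, reversing the order so that the selectivity-determining event is a sulfonylation. Diol 8 is treated with N-phenylbis(trifluoromethanesulfonimide) (1.0 equiv, K2CO3, THF, rt) to give 3-hydroxy-2-[2,5-bis(benzyloxy)phenyl]-5-methoxyphenyl trifluoromethanesulfonate F6. The strongly electron-withdrawing triflate makes the second phenoxide less nucleophilic, which should hold the reaction at the mono-triflate. Benzylation of F6 (BnBr, K2CO3, acetone, rt) then gives 10.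

**Further compounds**

F1 | step 7 | 1-(benzyloxy)-3-vinylbenzene | C=Cc1cccc(OCc2ccccc2)c1
F2 | step 7 | 9-{2-[3-(benzyloxy)phenyl]ethyl}-9-borabicyclo[3.3.1]nonane | c1ccc(COc2cccc(CCB3C4CCCC3CCC4)c2)cc1
F3 | step 8 | 1-[3-(benzyloxy)phenyl]-2-{3-(benzyloxy)-2-[2,5-bis(benzyloxy)phenyl]-5-methoxyphenyl}ethanol (racemic) | COc1cc(OCc2ccccc2)c(-c2cc(OCc3ccccc3)ccc2OCc2ccccc2)c(CC(O)c2cccc(OCc3ccccc3)c2)c1
F4 | step 8 | 1-[3-(benzyloxy)phenyl]-2-{3-(benzyloxy)-2-[2,5-bis(benzyloxy)phenyl]-5-methoxyphenyl}ethyl methanesulfonate (racemic) | COc1cc(OCc2ccccc2)c(-c2cc(OCc3ccccc3)ccc2OCc2ccccc2)c(CC(OS(C)(=O)=O)c2cccc(OCc3ccccc3)c2)c1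
F5 | step 8 | 1-(benzyloxy)-2-[2,5-bis(benzyloxy)phenyl]-3-{(E)-2-[3-(benzyloxy)phenyl]ethenyl}-5-methoxybenzene | COc1cc(OCc2ccccc2)c(-c2cc(OCc3ccccc3)ccc2OCc2ccccc2)c(/C=C/c2cccc(OCc3ccccc3)c2)c1
F6 | step 5 | 3-hydroxy-2-[2,5-bis(benzyloxy)phenyl]-5-methoxyphenyl trifluoromethanesulfonate | COc1cc(O)c(-c2cc(OCc3ccccc3)ccc2OCc2ccccc2)c(OS(=O)(=O)C(F)(F)F)c1
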